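**Retrosynthetic overview**

1. Locants used below: ring A = C1 (bears the exocyclic CH2), C2, C3=C4, C5 (CMe2), C6; C7 = carbinol carbon; C8=C9 = side-chain alkene; ring B = the bromohydrin cyclohexane.
2. Key disconnection: the ring bond C1–C6 and the chain bond C7–C8 are cut in one operation, with C7–OH read as C7–B. The precursors are the acyclic (E)-alkenylboronic ester 26 (C6=C7–B, carrying the C1 vinyl bromide on the C2–C5 tether) and the ring B alkenyl iodide 13.
3. Enabling feature: C6 (ring A) and C7 (carbinol, allylic to C8=C9) are vicinal stereocenters, and C1 and the oxygen are syn along C5–C6–C7–C8. This is the pattern left by an anti carbopalladation/1,2-boron-to-carbon shift across an (E)-C6=C7 alkenyl borate; the cis C3=C4 bond and the C5 gem-dimethyl group of ring A hold C1 over C6.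
4. Ring B comes intact from (S)-limonene: both epoxide isomers converge on one trans-diaxial diol, a cyclic sulfate/bromide inversion gives the cis bromohydrin, and carboalumination gives the (E)-alkenyl iodide.
5. Order of ring formation: ring B is present from the start (chiral pool); ring A is closed in step 16, followed only by C–B oxidation and desilylation.

Key step: step 16

Assumption: the enantiomer of the chiral ferrocene bisphosphine of step 16 that delivers C1 to the required face of C6 in a ring-closing mode is fixed in a first screen, and the route is written for it.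

**Route**

Step 1
Reactants: 1 (S)-limonene
Product: 2 (4S)-limonene 1,2-oxide (mixture of cis and trans epoxides)
Conditions: mCPBA (1.0 equiv), CH2Cl2, 0 °C
Reagents that add atoms: meta-chloroperoxybenzoic acid, OOC(=O)c1cccc(Cl)c1
Why: Prilezhaev epoxidation takes the electron-rich trisubstituted ring alkene before the isopropenyl group; the facial ratio does not matter because both epoxides are used in step 2.

Step 2
Reactants: 2 (4S)-limonene 1,2-oxide
Product: 3 (1R,2R,4S)-1-methyl-4-(prop-1-en-2-yl)cyclohexane-1,2-diol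
Conditions: H2SO4 (dilute aq.), THF, 0 °C
Reagents that add atoms: water, O
Why: Acid-catalysed epoxide hydrolysis is stereoconvergent: trans-diaxial (Fürst–Plattner) opening of the cis epoxide at the tertiary carbon and of the trans epoxide at the secondary carbon should give the same diol, so both carbinol centers are set by the C4 center of limonene.

Step 3
Reactants: 3 limonene-1,2-diol
Product: 4 1-[(1S,3R,4R)-3,4-dihydroxy-4-methylcyclohexyl]ethan-1-one
Conditions: O3, CH2Cl2/MeOH, −78 °C; Me2S
Reagents that add atoms: ozone, [O-][O+]=O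
Why: Ozonolysis with reductive work-up cleaves the only remaining alkene to the methyl ketone, which tolerates the oxidant of step 4.

Step 4
Reactants: 4 keto diol
Product: 6 cyclic sulfate of diol 4 (1,3,2-dioxathiolane 2,2-dioxide trans-fused to the cyclohexane), via cyclic sulfite 5 (not isolated)
Conditions: SOCl2, Et3N, CH2Cl2, 0 °C; then RuCl3 (cat.), NaIO4, MeCN/H2O, 0 °C
Reagents that add atoms: thionyl chloride, O=S(Cl)Cl; sodium periodate, [Na+].[O-]I(=O)(=O)=O
Why: Cyclic sulfite formation and RuO4 oxidation (cyclic sulfate synthesis from a 1,2-diol) activate the secondary C–O bond while tying up the tertiary oxygen, which would otherwise close the epoxide; no stereocenter is touched.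

Step 5
Reactants: 6 cyclic sulfate
Product: 8 1-[(1S,3S,4R)-3-bromo-4-hydroxy-4-methylcyclohexyl]ethan-1-one, via lithium sulfate monoester 7 (not isolated)
Conditions: LiBr, THF, reflux; then H2SO4 (cat.), H2O, THF, rt
Reagents that add atoms: lithium bromide, [Li+].[Br-]
Why: SN2 opening of the cyclic sulfate by bromide at the secondary carbon inverts that center and gives the cis bromohydrin (bromine equatorial), and acid hydrolysis of the sulfate monoester by S–O cleavage leaves the tertiary carbinol unchanged.

Step 6
Reactants: 8 bromohydrin ketone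
Product: 9 1-{(1S,3S,4R)-3-bromo-4-methyl-4-[(trimethylsilyl)oxy]cyclohexyl}ethan-1-one
Conditions: N-(trimethylsilyl)imidazole, CH2Cl2, rt
Reagents that add atoms: N-(trimethylsilyl)imidazole, C[Si](C)(C)n1ccnc1
Why: Silylation with a reagent that does not enolize the ketone masks the tertiary hydroxyl group, whose alkoxide could trigger semipinacol ring contraction of the cis bromohydrin in the basic steps that follow.

Step 7
Reactants: 9 silyl ether ketone
Product: 11 {[(1R,2S,4S)-2-bromo-4-ethynyl-1-methylcyclohexyl]oxy}trimethylsilane, via enol triflate 10 (not isolated)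
Conditions: LiN(i-Pr)2, THF, −78 °C; N-(5-chloropyridin-2-yl)-1,1,1-trifluoro-N-[(trifluoromethyl)sulfonyl]methanesulfonamide; then LiN(i-Pr)2 (2.2 equiv), −78 to −40 °C; NH4Cl (aq.)
Reagents that add atoms: none
Why: Kinetic deprotonation of the methyl group, O-triflation of the enolate and E2 elimination of triflate from the 2-triflyloxy-1-alkene give the terminal alkyne (ketone-to-alkyne conversion through the enol triflate); the ring stereocenters are not involved.

Step 8
Reactants: 11 alkyne
Product: 13 {[(1R,2S,4S)-2-bromo-4-[(1E)-1-iodoprop-1-en-2-yl]-1-methylcyclohexyl]oxy}trimethylsilane, via alkenylalane 12 (not isolated)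
Conditions: Me3Al, Cp2ZrCl2 (0.25 equiv), CH2Cl2, 0 °C to rt; then I2, THF, −30 °C
Reagents that add atoms: trimethylaluminium, C[Al](C)C; iodine, II
Why: Negishi zirconium-catalysed carboalumination adds methyl and aluminium syn across the terminal alkyne, and iodinolysis of the C–Al bond with retention gives the (E)-trisubstituted alkenyl iodide.

Step 9
Reactants: 14 3-bromobut-3-en-1-ol
Product: 15 2-bromo-4-iodobut-1-ene
Conditions: I2, PPh3, imidazole, CH2Cl2, 0 °C
Reagents that add atoms: iodine, II
Why: Appel-type iodination of the primary alcohol (SN2 on the alkoxyphosphonium salt); the vinyl bromide is inert.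

Step 10
Reactants: 15 2-bromo-4-iodobut-1-ene
Product: 16 (3-bromobut-3-en-1-yl)triphenylphosphonium iodide
Conditions: PPh3, MeCN, reflux
Reagents that add atoms: triphenylphosphine, c1ccc(cc1)P(c1ccccc1)c1ccccc1
Why: SN2 quaternization of triphenylphosphine by the primary iodide gives the Wittig salt.

Step 11
Reactants: 17 methyl 3-hydroxy-2,2-dimethylpropanoate
Product: 18 methyl 2,2-dimethyl-3-oxopropanoate
Conditions: Dess–Martin periodinane, CH2Cl2, rt
Reagents that add atoms: none
Why: Dess–Martin oxidation of the primary alcohol gives an aldehyde that has no α-hydrogen and so cannot enolize or self-condense.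

Step 12
Reactants: 16 phosphonium iodide; 18 aldehyde ester
Product: 20 methyl (3Z)-6-bromo-2,2-dimethylhepta-3,6-dienoate, via phosphorus ylide 19 (not isolated)
Conditions: NaN(SiMe3)2, THF, −78 °C; then 18, −78 °C to rt
Reagents that add atoms: none
Why: Wittig olefination of the hindered aldehyde with a non-stabilized ylide under lithium-free conditions proceeds through the cis oxaphosphetane and should give the Z alkene (the future C3=C4 bond of ring A).

Step 13
Reactants: 20 Z dienoate
Product: 22 (4Z)-7-bromo-3,3-dimethylocta-4,7-dien-1-yne, via aldehyde 21 (not isolated)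
Conditions: i-Bu2AlH (1.1 equiv), CH2Cl2, −78 °C; then MeOH, K2CO3, dimethyl (1-diazo-2-oxopropyl)phosphonate, −78 °C to rt
Reagents that add atoms: dimethyl (1-diazo-2-oxopropyl)phosphonate, COP(=O)(OC)C(=[N+]=[N-])C(C)=O
Why: Half-reduction of the hindered ester to the aldehyde and Seyferth–Gilbert homologation in the same flask give the terminal alkyne; the aldehyde has no α-hydrogen and the Z alkene is not touched.

Step 14
Reactants: 23 acenaphthoquinone
Product: 24 cis-1,2-dimethyl-1,2-dihydroacenaphthylene-1,2-diol (meso)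
Conditions: MeMgBr (3 equiv), THF, 0 °C to rt; NH4Cl (aq.); crystallization
Reagents that add atoms: methylmagnesium bromide, C[Mg]Br
Why: Double Grignard addition to the 1,2-diketone gives the ditertiary diol, and the cis isomer (the only one able to form a five-membered boronate) is secured by crystallization.

Step 15
Reactants: 22 enyne; 24 cis diol
Product: 26 (1E,4Z)-7-bromo-3,3-dimethylocta-1,4,7-trien-1-ylboronic acid ester of diol 24, via catechol boronate 25 (not isolated)
Conditions: catecholborane, Cy2BH (5 mol %), THF, rt; then 24, rt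
Reagents that add atoms: catecholborane, [H]B1Oc2ccccc2O1
Why: Borane-catalysed hydroboration of the terminal alkyne is syn and anti-Markovnikov and gives the (E)-alkenylboronate, and transesterification of the labile catechol ester installs the hindered diol ligand that later disfavours direct boron-to-palladium transfer.

Step 16
Reactants: 13 alkenyl iodide; 26 alkenylboronic ester
Product: 29 ring-closed allylic boronic ester of diol 24 (boron on the future carbinol carbon), via alkenyllithium 27 (not isolated), via borate complex 28 (not isolated)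
Conditions: 13, t-BuLi (2.0 equiv), Et2O, −78 °C; then 26, THF, −78 °C to rt; then Pd(OAc)2 (5 mol %), 1,1'-bis[bis(4-methoxy-3,5-dimethylphenyl)phosphino]-2,2'-bis[α-(dimethylamino)benzyl]ferrocene (6 mol %; Mandyphos ligand of the handedness required for 29), NaOTf, THF, 60 °C
Reagents that add atoms: none
Why: Proposed new method: iodine–lithium exchange gives alkenyllithium 27, which adds to the boron of 26 to give the bis(alkenyl) borate 28; zerovalent palladium inserts into the C1–Br bond, the cationic C1–Pd unit binds the tethered C6=C7 bond and induces a 1,2-shift of the ring B alkenyl carbon C8 from boron to C7 anti to palladium, and reductive elimination from the resulting palladacycle forms the C1–C6 bond. The closest known reaction type is the intermolecular palladium/ferrocene-bisphosphine conjunctive cross-coupling of alkenylboron ate complexes with C(sp2) halides or triflates, established for bis(alkenyl) borates (alkenyl migration, allylic boronate products) and for β-substituted alkenyl boronates with this diol ligand (anti addition, two adjacent stereocenters); new here is that the electrophile is tethered, so that the coupling closes a ring. Ring A closes in a 6-exo-trig mode (C1 onto C6, C7 left outside the ring), the cis C3=C4 bond and the C5 gem-dimethyl group holding C1–Pd over C6. The C6 center is set by the face of the C6=C7 bond that palladium binds (the si face of C6 is needed, chosen by the chiral bisphosphine), and the C7 center is fixed relative to C6 by the anti-periplanar migration across the (E)-alkene, which gives the syn C1/boron arrangement that becomes (6R,7R). The step needs the metallate shift to outrun direct alkenyl transfer from boron to palladium and needs C6=C7, not C8=C9, as the acceptor: the hindered diol ligand slows transmetalation, Suzuki–Miyaura closure through C7 would require a trans double bond in a seven-membered ring, and attack at C8=C9 would require a nine-membered ring.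

Step 17
Reactants: 29 allylic boronic ester
Product: 30 (1R,2E)-3-{(1S,3S,4R)-3-bromo-4-methyl-4-[(trimethylsilyl)oxy]cyclohexyl}-1-[(1R)-2,2-dimethyl-6-methylidenecyclohex-3-en-1-yl]but-2-en-1-ol
Conditions: NaBO3·4H2O, THF/H2O, rt
Reagents that add atoms: sodium perborate tetrahydrate, O.O.O.O.[Na+].[O-]OB=O
Why: Oxidation of the secondary allylic C–B bond by 1,2-migration from boron to oxygen proceeds with retention and without allylic transposition, so the carbinol configuration set in step 16 is kept.

Step 18
Reactants: 30 silyl ether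
Product: 31 (1R,2E)-3-[(1S,3S,4R)-3-bromo-4-hydroxy-4-methylcyclohexyl]-1-[(1R)-2,2-dimethyl-6-methylidenecyclohex-3-en-1-yl]but-2-en-1-ol (target)
Conditions: citric acid (cat.), MeOH, 0 °C
Reagents that add atoms: none
Why: Mild acid-catalysed methanolysis cleaves the tertiary trimethylsilyl ether without ionizing the allylic alcohol and without forming the alkoxide of the cis bromohydrin.

**Compound list**

1 | (S)-limonene | CC(=C)[C@H]1CCC(C)=CC1 | starting material
2 | (4S)-limonene 1,2-oxide, both epoxide diastereomers | CC(=C)[C@H]1CCC2(C)OC2C1 | intermediate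
3 | (1R,2R,4S)-1-methyl-4-(prop-1-en-2-yl)cyclohexane-1,2-diol | CC(=C)[C@H]1CC[C@@](C)(O)[C@H](O)C1 | intermediate
4 | 1-[(1S,3R,4R)-3,4-dihydroxy-4-methylcyclohexyl]ethan-1-one | CC(=O)[C@H]1CC[C@@](C)(O)[C@H](O)C1 | intermediate
5 | cyclic sulfite of 4 (sulfur epimers) | CC(=O)[C@H]1CC[C@@]2(C)OS(=O)O[C@@H]2C1 | intermediate
6 | cyclic sulfate of 4 | CC(=O)[C@H]1CC[C@@]2(C)OS(=O)(=O)O[C@@H]2C1 | intermediate
7 | lithium (1R,2S,4S)-4-acetyl-2-bromo-1-methylcyclohexyl sulfate | CC(=O)[C@H]1CC[C@@](C)(OS(=O)(=O)[O-])[C@@H](Br)C1.[Li+] | intermediate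
8 | 1-[(1S,3S,4R)-3-bromo-4-hydroxy-4-methylcyclohexyl]ethan-1-one | CC(=O)[C@H]1CC[C@@](C)(O)[C@@H](Br)C1 | intermediate
9 | 1-{(1S,3S,4R)-3-bromo-4-methyl-4-[(trimethylsilyl)oxy]cyclohexyl}ethan-1-one | CC(=O)[C@H]1CC[C@@](C)(O[Si](C)(C)C)[C@@H](Br)C1 | intermediate
10 | enol triflate of 9 (2-triflyloxy-1-alkene) | C=C(OS(=O)(=O)C(F)(F)F)[C@H]1CC[C@@](C)(O[Si](C)(C)C)[C@@H](Br)C1 | intermediate
11 | {[(1R,2S,4S)-2-bromo-4-ethynyl-1-methylcyclohexyl]oxy}trimethylsilane | C#C[C@H]1CC[C@@](C)(O[Si](C)(C)C)[C@@H](Br)C1 | intermediate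
12 | (E)-alkenyl(dimethyl)alane from 11 | C[Al](C)/C=C(\C)[C@H]1CC[C@@](C)(O[Si](C)(C)C)[C@@H](Br)C1 | intermediate
13 | {[(1R,2S,4S)-2-bromo-4-[(1E)-1-iodoprop-1-en-2-yl]-1-methylcyclohexyl]oxy}trimethylsilane | I/C=C(\C)[C@H]1CC[C@@](C)(O[Si](C)(C)C)[C@@H](Br)C1 | intermediate
14 | 3-bromobut-3-en-1-ol | C=C(Br)CCO | starting material
15 | 2-bromo-4-iodobut-1-ene | C=C(Br)CCI | intermediate
16 | (3-bromobut-3-en-1-yl)triphenylphosphonium iodide | C=C(Br)CC[P+](c1ccccc1)(c1ccccc1)c1ccccc1.[I-] | intermediate
17 | methyl 3-hydroxy-2,2-dimethylpropanoate | COC(=O)C(C)(C)CO | starting material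
18 | methyl 2,2-dimethyl-3-oxopropanoate | COC(=O)C(C)(C)C=O | intermediate
19 | (3-bromobut-3-en-1-ylidene)triphenylphosphorane | C=C(Br)CC=P(c1ccccc1)(c1ccccc1)c1ccccc1 | intermediate
20 | methyl (3Z)-6-bromo-2,2-dimethylhepta-3,6-dienoate | COC(=O)C(C)(C)/C=C\CC(Br)=C | intermediate
21 | (3Z)-6-bromo-2,2-dimethylhepta-3,6-dienal | O=CC(C)(C)/C=C\CC(Br)=C | intermediate
22 | (4Z)-7-bromo-3,3-dimethylocta-4,7-dien-1-yne | C#CC(C)(C)/C=C\CC(Br)=C | intermediate
23 | acenaphthoquinone (acenaphthylene-1,2-dione) | O=C1C(=O)c2cccc3cccc1c23 | starting material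
24 | cis-1,2-dimethyl-1,2-dihydroacenaphthylene-1,2-diol (meso) | C[C@@]1(O)c2cccc3cccc(c23)[C@]1(C)O | intermediate
25 | 2-[(1E,4Z)-7-bromo-3,3-dimethylocta-1,4,7-trien-1-yl]-1,3,2-benzodioxaborole | C=C(Br)C/C=C\C(C)(C)/C=C/B1Oc2ccccc2O1 | intermediate
26 | (1E,4Z)-7-bromo-3,3-dimethylocta-1,4,7-trien-1-ylboronic acid ester of diol 24 | C=C(Br)C/C=C\C(C)(C)/C=C/B1O[C@]2(C)c3cccc4cccc(c34)[C@]2(C)O1 | intermediate
27 | (E)-alkenyllithium from 13 | [Li]/C=C(\C)[C@H]1CC[C@@](C)(O[Si](C)(C)C)[C@@H](Br)C1 | intermediate
28 | lithium bis(alkenyl) borate from 26 and 27 | [Li+].C=C(Br)C/C=C\C(C)(C)/C=C/[B-]1(/C=C(\C)[C@H]2CC[C@@](C)(O[Si](C)(C)C)[C@@H](Br)C2)O[C@]3(C)c4cccc5cccc(c45)[C@]3(C)O1 | intermediate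
29 | ring-closed allylic boronic ester of diol 24 (30 with boron in place of the hydroxyl oxygen; new stereocenters arranged as in 31) | C=C1CC=CC(C)(C)[C@@H]1[C@H](B2O[C@]3(C)c4cccc5cccc(c45)[C@]3(C)O2)/C=C(\C)[C@H]6CC[C@@](C)(O[Si](C)(C)C)[C@@H](Br)C6 | intermediate
30 | (1R,2E)-3-{(1S,3S,4R)-3-bromo-4-methyl-4-[(trimethylsilyl)oxy]cyclohexyl}-1-[(1R)-2,2-dimethyl-6-methylidenecyclohex-3-en-1-yl]but-2-en-1-ol | C=C1CC=CC(C)(C)[C@@H]1[C@H](O)/C=C(\C)[C@H]1CC[C@@](C)(O[Si](C)(C)C)[C@@H](Br)C1 | intermediate
31 | (1R,2E)-3-[(1S,3S,4R)-3-bromo-4-hydroxy-4-methylcyclohexyl]-1-[(1R)-2,2-dimethyl-6-methylidenecyclohex-3-en-1-yl]but-2-en-1-ol | C=C1CC=CC(C)(C)[C@@H]1[C@H](O)/C=C(\C)[C@H]1CC[C@@](C)(O)[C@@H](Br)C1 | target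

**Step count and risks**

Total step count: 18. Longest linear sequence: 11 steps (steps 1 to 8, then 16 to 18).

Steps most likely to fail:

Step 16. The borate may transfer an alkenyl group directly from boron to palladium (open-chain Suzuki–Miyaura coupling without ring closure), the bisphosphine may give poor face selectivity at C6 in the ring-closing mode, or bromine–lithium exchange at the ring bromide may compete while 27 is generated. The fallback closes the same C1–C6 bond by known enolate chemistry; it sets out from 22 and 13 and comes back at 30. Hydroboration of 22 with Cy2BH and oxidation with NaBO3 gives (4Z)-7-bromo-3,3-dimethylocta-4,7-dienal F1. Alkenyllithium 27 (from 13 and t-BuLi) adds to it to give the open-chain dienol F2 as a carbinol mixture, and Dess–Martin oxidation gives the cross-conjugated enone F3. Intramolecular palladium-catalysed ketone α-alkenylation (Pd(PPh3)4, KOPh, THF) then closes ring A to the β,γ-unsaturated ketone F4, as both epimers at the ring carbon. CBS reduction (BH3·SMe2 with the 1-methyl-3,3-diphenyltetrahydro-1H,3H-pyrrolo[1,2-c][1,3,2]oxazaborole enantiomer that gives the R carbinol) and chromatographic separation of the diastereomers lead to 30.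

Step 5. Ionization at the tertiary sulfate carbon or E2 elimination may outrun SN2 attack of bromide at the hindered secondary carbon, whose axial approach is syn to the axial acetyl group. The fallback inverts a simple sulfonate instead; it sets out from 4 and comes back at 9, so that steps 4 to 6 are bypassed. Exhaustive silylation of 4 with N-(trimethylsilyl)imidazole gives the bis(trimethylsilyl) ether F5. Selective methanolysis of the less hindered secondary silyl ether (K2CO3, MeOH, −20 °C) gives the tertiary monosilyl ether F6, and Tf2O/pyridine gives the axial secondary triflate F7. Bu4NBr in toluene displaces the triflate with inversion to give 9.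

Step 7. The excess amide base may attack the secondary bromide (elimination or substitution), or elimination of the enol triflate may stop short. The fallback reaches the alkenyl iodide without an alkyne; it sets out from 9 and comes back at 13, so that steps 7 and 8 are bypassed. Boron-Wittig olefination of 9 with CH2(Bpin)2 and lithium 2,2,6,6-tetramethylpiperidide gives the (E)-trisubstituted alkenyl pinacol boronate F8 (E isomer separated). Iododeboronation with N-iodosuccinimide with retention gives 13.

**Further compounds**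

F1 | step 16 | (4Z)-7-bromo-3,3-dimethylocta-4,7-dienal | O=CCC(C)(C)/C=C\CC(Br)=C
F2 | step 16 | (2E,7Z)-10-bromo-2-{(1S,3S,4R)-3-bromo-4-methyl-4-[(trimethylsilyl)oxy]cyclohexyl}-6,6-dimethylundeca-2,7,10-trien-4-ol (carbinol epimers) | C=C(Br)C/C=C\C(C)(C)CC(O)/C=C(\C)[C@H]1CC[C@@](C)(O[Si](C)(C)C)[C@@H](Br)C1
F3 | step 16 | (2E,7Z)-10-bromo-2-{(1S,3S,4R)-3-bromo-4-methyl-4-[(trimethylsilyl)oxy]cyclohexyl}-6,6-dimethylundeca-2,7,10-trien-4-one | C=C(Br)C/C=C\C(C)(C)CC(=O)/C=C(\C)[C@H]1CC[C@@](C)(O[Si](C)(C)C)[C@@H](Br)C1
F4 | step 16 | (2E)-3-{(1S,3S,4R)-3-bromo-4-methyl-4-[(trimethylsilyl)oxy]cyclohexyl}-1-(2,2-dimethyl-6-methylidenecyclohex-3-en-1-yl)but-2-en-1-one (ring epimers) | C=C1CC=CC(C)(C)C1C(=O)/C=C(\C)[C@H]1CC[C@@](C)(O[Si](C)(C)C)[C@@H](Br)C1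
F5 | step 5 | 1-{(1S,3R,4R)-4-methyl-3,4-bis[(trimethylsilyl)oxy]cyclohexyl}ethan-1-one | CC(=O)[C@H]1CC[C@@](C)(O[Si](C)(C)C)[C@H](O[Si](C)(C)C)C1
F6 | step 5 | 1-{(1S,3R,4R)-3-hydroxy-4-methyl-4-[(trimethylsilyl)oxy]cyclohexyl}ethan-1-one | CC(=O)[C@H]1CC[C@@](C)(O[Si](C)(C)C)[C@H](O)C1
F7 | step 5 | (1R,2R,5S)-5-acetyl-2-methyl-2-[(trimethylsilyl)oxy]cyclohexyl trifluoromethanesulfonate | CC(=O)[C@H]1CC[C@@](C)(O[Si](C)(C)C)[C@H](OS(=O)(=O)C(F)(F)F)C1
F8 | step 7 | 2-{(1E)-2-[(1S,3S,4R)-3-bromo-4-methyl-4-(trimethylsilyloxy)cyclohexyl]prop-1-en-1-yl}-4,4,5,5-tetramethyl-1,3,2-dioxaborolane | CC1(C)OB(/C=C(\C)[C@H]2CC[C@@](C)(O[Si](C)(C)C)[C@@H](Br)C2)OC1(C)C
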